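**Retrosynthetic overview**

1. The target comes from water opening the 8α,9α-epoxide at C8 with inversion; the epoxide comes from the 6α-aryl ester of dauc-8-ene-4β,6α-diol **29**.
2. **29** comes from the bicyclic C6 ketone: the 4β-hydroxyl directs reduction at C6, and the C8 methyl and 8,9-alkene are installed by two Saegusa oxidations, a cuprate addition and a deconjugation.
3. Key disconnection C3–C4 (ring A, five-membered). The strategy rests on C4: a tertiary carbinol that carries the isopropyl group, is bonded to ring-fusion carbon C5 and lies β to the C6 oxygen. Ring A is therefore closed by a SmI2 Barbier addition of the primary C3 iodide to the C4 isopropyl ketone, with the C6 dioxolane as chelating anchor.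
4. Precursor **16** comes from ring B (seven-membered), built on cycloheptane-1,3-dione. C1 is set by copper-catalysed enantioselective conjugate vinylation with aldol trapping by isobutyraldehyde. C5 is set by thexylborane cyclic hydroboration of the resulting 1,4-diene, the hydrogen being delivered through the C1 vinyl tether; the same step installs the C3 and C4 oxygens.
5. Ring order: ring B is present from the start; ring A is formed in step 10.

Key step: step 10

Assumption: locants follow the daucane skeleton of the target (C1 quaternary carbon, C4 carbinol, C5 ring-fusion CH, C6 ester carbon, C8 and C9 diol carbons), and β is the face of the C1 methyl group. The alkylidene compounds **10**–**12** are drawn as the Z isomers expected on steric grounds; the E isomers would converge on the same ketone **16**.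

**Route**

Step 1
Reactants: 1 cycloheptane-1,3-dione
Product: 2 3-(2-methylpropoxy)cyclohept-2-en-1-one
Conditions: i-BuOH, TsOH·H2O (cat.), toluene, reflux, Dean–Stark
Reagents that add atoms: 2-methylpropan-1-ol CC(C)CO
Why: Acid-catalysed condensation of a cyclic 1,3-diketone with an alcohol under water removal gives the vinylogous ester, which differentiates the two carbonyl groups (no stereocentre is formed).

Step 2
Reactants: 2 3-(2-methylpropoxy)cyclohept-2-en-1-one
Product: 4 3-methylcyclohept-2-en-1-one, via lithium carbinolate adduct 3 (not isolated)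
Conditions: MeLi, Et2O, −78 to 0 °C; then 1 M HCl, rt
Reagents that add atoms: methyllithium C[Li]; water O
Why: Stork–Danheiser sequence, in which 1,2-addition to the vinylogous ester carbonyl and acidic hydrolysis with allylic transposition give the β-methyl enone.

Step 3
Reactants: 4 3-methylcyclohept-2-en-1-one; 5 ethynyltrimethylsilane; 6 2-methylpropanal
Product: 8 (3R)-2-(1-hydroxy-2-methylpropyl)-3-methyl-3-[1-(trimethylsilyl)ethenyl]cycloheptan-1-one (diastereomer mixture at C2 and at the carbinol carbon), via aluminium enolate 7 (not isolated)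
Conditions: 5, i-Bu2AlH, hexanes/THF, 55 °C; then 4, Cu(OTf)2 (5 mol%), chiral N-(2-sulfonatoaryl)-4,5-diphenylimidazolinium carbene precursor (5 mol%), Ag2O, THF, 4 °C; then 6, −78 °C; aq. KNaC4H4O6
Reagents that add atoms: none
Why: Copper-catalysed enantioselective conjugate addition of a silyl-substituted vinylaluminium reagent to a β-methyl cycloalkenone should create the C1 quaternary centre (R in 8, set by the chosen antipode of the chiral carbene ligand), and the regiodefined aluminium enolate is trapped at C5 by aldol addition; the two carbinol-related centres are erased in step 4.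

Step 4
Reactants: 8 the aldol from step 3
Product: 10 (2Z,3R)-3-methyl-2-(2-methylpropylidene)-3-[1-(trimethylsilyl)ethenyl]cycloheptan-1-one, via methanesulfonate 9 (not isolated)
Conditions: MsCl, Et3N, CH2Cl2, 0 °C; then DBU, rt
Reagents that add atoms: none
Why: Mesylation and E1cB elimination of the β-hydroxy ketone should give the conjugated exocyclic enone, with the isopropyl group turned away from the quaternary C1.

Step 5
Reactants: 10 the silylated dienone
Product: 11 (2Z,3S)-3-ethenyl-3-methyl-2-(2-methylpropylidene)cycloheptan-1-one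
Conditions: CF3CO2H, CH2Cl2, 0 °C to rt
Reagents that add atoms: none
Why: Protodesilylation of the vinylsilane (ipso protonation, loss of silicon from the β-silyl cation) leaves the plain vinyl group; C1 is untouched and its descriptor changes only through the priority rules.

Step 6
Reactants: 11 the dienone
Product: 12 (6Z,7S)-7-ethenyl-7-methyl-6-(2-methylpropylidene)-1,4-dioxaspiro[4.6]undecane
Conditions: TMSOCH2CH2OTMS, TMSOTf (cat.), CH2Cl2, −78 to −20 °C; pyridine
Reagents that add atoms: 1,2-bis(trimethylsilyloxy)ethane C[Si](C)(C)OCCO[Si](C)(C)C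
Why: Aprotic ketalisation with the bis-silyl ether of ethylene glycol and catalytic silyl triflate converts enones into dioxolanes at low temperature without moving the double bond, and masks C6 for the borane and samarium steps.

Step 7
Reactants: 12 the diene ketal
Product: 14 (1S)-1-[(6R,7S)-7-(2-hydroxyethyl)-7-methyl-1,4-dioxaspiro[4.6]undecan-6-yl]-2-methylpropan-1-ol, via cyclic thexylborane 13 (not isolated)
Conditions: ThxBH2 (from BH3·THF and 2,3-dimethylbut-2-ene), THF, −20 °C to rt, dilute; then NaOH, H2O2, 0 °C to rt
Reagents that add atoms: hydrogen peroxide OO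
Why: Cyclic hydroboration of a 1,4-diene with thexylborane: the vinyl group is hydroborated first at C3, and the tethered B–H then adds across C5=C4 inside a six-membered borinane (boron at C4, hydrogen at C5 on the face of the C1 arm), which sets C5 with its hydrogen cis to the arm and the C4 carbon trans to it; oxidation with retention gives the 1,5-diol.

Step 8
Reactants: 14 the diol
Product: 15 (1S)-1-[(6R,7S)-7-(2-iodoethyl)-7-methyl-1,4-dioxaspiro[4.6]undecan-6-yl]-2-methylpropan-1-ol
Conditions: I2, PPh3, imidazole, CH2Cl2, 0 °C
Reagents that add atoms: iodine II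
Why: Appel-type iodination should be selective for the primary alcohol, because the secondary carbinol is flanked by the isopropyl group and the fully substituted ring carbons.

Step 9
Reactants: 15 the iodo alcohol
Product: 16 1-[(6R,7S)-7-(2-iodoethyl)-7-methyl-1,4-dioxaspiro[4.6]undecan-6-yl]-2-methylpropan-1-one
Conditions: Dess–Martin periodinane, NaHCO3, CH2Cl2, rt
Reagents that add atoms: none
Why: Dess–Martin oxidation of the secondary alcohol under buffered, non-basic conditions gives the isopropyl ketone without epimerising C5 and without touching the iodide or the ketal.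

Step 10
Reactants: 16 the iodoethyl isobutyryl ketal
Product: 18 trans-fused 6,6-ethylenedioxy-4-isopropyl-1-methylbicyclo[5.3.0]decan-4β-ol (1S,4R,5R), via alkylsamarium 17 (not isolated)
Conditions: SmI2 (2.5 equiv), NiI2 (2 mol%), THF, 0 °C to rt; aq. NH4Cl
Reagents that add atoms: none
Why: Samarium Barbier reaction: divalent samarium, assisted by the nickel catalyst, reduces the primary C–I bond by two single-electron transfers to a C3 alkylsamarium of trivalent samarium, which adds to the C4 ketone; the closest known reaction type is the SmI2-promoted intramolecular Barbier cyclisation of ω-iodoalkyl ketones with chelation by a neighbouring oxygen function. Ring A closes in a 5-exo-trig mode, C3 attacking the carbonyl carbon C4. The new stereocentre C4 is controlled by a six-membered chelate of trivalent samarium between the C4 carbonyl oxygen and one dioxolane oxygen at C6, which holds the C–O bond on the side of the C5–C6 bond, and sterics act in the same sense because the isopropyl group avoids the spiro dioxolane and turns to the C5–H side. The step needs the 4-hydroxyl cis to C6 (4β) and reduction of the iodide before the ketone; the chelate secures the first, and the unbranched primary iodide together with the hindered, unactivated dialkyl ketone secures the second, while the ketal rules out retro-aldol cleavage of the alkoxide. The trans ring fusion is not made here but is carried over from C1 and C5 of 16.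

Step 11
Reactants: 18 the ketal alcohol
Product: 19 4-O-triethylsilyl ether of 18
Conditions: TESOTf, 2,6-lutidine, CH2Cl2, −78 to 0 °C
Reagents that add atoms: triethylsilyl trifluoromethanesulfonate CC[Si](CC)(CC)OS(=O)(=O)C(F)(F)F
Why: Silylation of the hindered tertiary alcohol with a silyl triflate gives an ether that blocks retro-aldol cleavage of the later β-hydroxy ketone in the base-mediated steps.

Step 12
Reactants: 19 the silyl ether ketal
Product: 20 trans-fused 4-isopropyl-1-methyl-4β-(triethylsilyloxy)bicyclo[5.3.0]decan-6-one
Conditions: PPTS, acetone/H2O, 55 °C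
Reagents that add atoms: water O
Why: Mild acid-catalysed ketal hydrolysis should free the C6 ketone while the hindered tertiary silyl ether survives and C5 is not epimerised.

Step 13
Reactants: 20 the C6 ketone
Product: 22 the corresponding 7-en-6-one, via silyl enol ether 21 (not isolated)
Conditions: LiN(i-Pr)2, TMSCl, THF, −78 °C; then Pd(OAc)2 (1.1 equiv), MeCN, rt
Reagents that add atoms: none
Why: Saegusa oxidation: kinetic enolisation occurs at the accessible C7 methylene rather than the hindered C5–H, and since C1 and C4 carry no hydrogen the dehydrogenation can only run toward C7–C8.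

Step 14
Reactants: 22 the 7-en-6-one
Product: 24 the 8-methyl-7-en-6-one, via methylated silyl enol ether 23 (not isolated)
Conditions: Me2CuLi (from MeLi and CuI), TMSCl, THF, −78 °C; then Pd(OAc)2 (1.1 equiv), MeCN, rt to 40 °C
Reagents that add atoms: lithium dimethylcuprate [Li+].C[Cu-]C
Why: Conjugate addition of the Gilman cuprate with in situ silylation places the methyl group on C8, and a second Saegusa oxidation of the regiodefined silyl enol ether restores the enone, which erases the transient C8 stereocentre.

Step 15
Reactants: 24 the 8-methyl-7-en-6-one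
Product: 27 the 8-methyl-8-en-6-one (4-O-triethylsilyl), via silyl dienol ether 25 (not isolated), via lithium dienolate 26 (not isolated)
Conditions: TMSOTf, Et3N, CH2Cl2, 0 °C to rt; evaporate; MeLi, THF, 0 °C; AcOH, −78 °C
Reagents that add atoms: none
Why: Deconjugation by kinetic α-protonation of an extended dienolate: equilibrating silylation should give the endocyclic linear dienol ether (the hindered C5–H is expected to stay), MeLi releases the lithium dienolate in the absence of a proton source, and acetic acid protonates C7 to leave the 8,9-alkene.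

Step 16
Reactants: 27 the silylated β,γ-enone
Product: 28 4β-hydroxy-8-methyl-8-en-6-one
Conditions: HF·pyridine, pyridine, THF, 0 °C to rt
Reagents that add atoms: none
Why: Fluoride-mediated cleavage of the tertiary silyl ether under buffered, weakly acidic conditions avoids the bases that would trigger retro-aldol cleavage or reconjugation.

Step 17
Reactants: 28 the hydroxy ketone
Product: 29 dauc-8-ene-4β,6α-diol
Conditions: Me4NBH(OAc)3, AcOH/MeCN, −30 °C
Reagents that add atoms: none
Why: Evans–Saksena reduction: the 4β-hydroxyl exchanges onto boron and delivers hydride internally to the β face of the C6 carbonyl, which should give the 6α-alcohol (anti 1,3-diol) that an external hydride is unlikely to favour because of the axial C1 methyl group.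

Step 18
Reactants: 29 the diol; 30 4-[(tert-butyldimethylsilyl)oxy]benzoic acid
Product: 31 4β-hydroxydauc-8-en-6α-yl 4-[(tert-butyldimethylsilyl)oxy]benzoate
Conditions: DCC, DMAP, CH2Cl2, rt
Reagents that add atoms: none
Why: Steglich esterification acylates the secondary 6-hydroxyl with retention at C6, the tertiary 4-hydroxyl being too hindered to react.

Step 19
Reactants: 31 the unsaturated ester
Product: 32 the 8α,9α-epoxide of 31
Conditions: mCPBA, NaHCO3, CH2Cl2, 0 °C
Reagents that add atoms: 3-chloroperoxybenzoic acid OOC(=O)c1cccc(Cl)c1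
Why: Prilezhaev epoxidation of the trisubstituted alkene should occur on the α face, away from the axial C1 methyl group that shields the β face.

Step 20
Reactants: 32 the epoxide
Product: 33 4β,8β,9α-trihydroxydaucan-6α-yl 4-[(tert-butyldimethylsilyl)oxy]benzoate
Conditions: HClO4 (cat.), THF/H2O, 0 °C
Reagents that add atoms: water O
Why: Acid-catalysed epoxide hydrolysis, in which water attacks the tertiary C8 from the β face with inversion (8β-OH, 8α-methyl) while the α oxygen stays on C9.

Step 21
Reactants: 33 the silylated triol ester
Product: 34 4β,8β,9α-trihydroxydaucan-6α-yl 4-hydroxybenzoate (target)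
Conditions: Bu4NF, AcOH, THF, 0 °C
Reagents that add atoms: none
Why: Fluoride cleavage of the aryl silyl ether, buffered with acetic acid so that the benzoate ester and the triol are left intact.

**Compound list**

1 | cycloheptane-1,3-dione | O=C1CCCCC(=O)C1 | starting material
2 | 3-(2-methylpropoxy)cyclohept-2-en-1-one | CC(C)COC1=CC(=O)CCCC1 | intermediate
3 | lithium 1-methyl-3-(2-methylpropoxy)cyclohept-2-en-1-olate (racemic, not isolated) | CC(C)COC1=CC(C)(O[Li])CCCC1 | intermediate
4 | 3-methylcyclohept-2-en-1-one | CC1=CC(=O)CCCC1 | intermediate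
5 | ethynyltrimethylsilane | C#C[Si](C)(C)C | starting material
6 | 2-methylpropanal | CC(C)C=O | starting material
7 | diisobutylaluminium (R)-3-methyl-3-[1-(trimethylsilyl)ethenyl]cyclohept-1-en-1-olate (not isolated) | CC(C)C[Al](CC(C)C)OC1=C[C@](C)(C(=C)[Si](C)(C)C)CCCC1 | intermediate
8 | (3R)-2-(1-hydroxy-2-methylpropyl)-3-methyl-3-[1-(trimethylsilyl)ethenyl]cycloheptan-1-one (mixture at C2 and the carbinol carbon) | CC(C)C(O)C1C(=O)CCCC[C@@]1(C)C(=C)[Si](C)(C)C | intermediate
9 | methanesulfonate of 8 (not isolated) | CC(C)C(OS(C)(=O)=O)C1C(=O)CCCC[C@@]1(C)C(=C)[Si](C)(C)C | intermediate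
10 | (2Z,3R)-3-methyl-2-(2-methylpropylidene)-3-[1-(trimethylsilyl)ethenyl]cycloheptan-1-one | CC(C)/C=C1\C(=O)CCCC[C@@]1(C)C(=C)[Si](C)(C)C | intermediate
11 | (2Z,3S)-3-ethenyl-3-methyl-2-(2-methylpropylidene)cycloheptan-1-one | CC(C)/C=C1\C(=O)CCCC[C@@]1(C)C=C | intermediate
12 | (6Z,7S)-7-ethenyl-7-methyl-6-(2-methylpropylidene)-1,4-dioxaspiro[4.6]undecane | CC(C)/C=C1\C2(OCCO2)CCCC[C@@]1(C)C=C | intermediate
13 | B-thexyl borinane with boron bridging C3 and C4, trans-fused to the dioxaspiro ring (not isolated) | CC(C)[C@@H]1B(C(C)(C)C(C)C)CC[C@]2(C)CCCCC3(OCCO3)[C@@H]12 | intermediate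
14 | (1S)-1-[(6R,7S)-7-(2-hydroxyethyl)-7-methyl-1,4-dioxaspiro[4.6]undecan-6-yl]-2-methylpropan-1-ol | CC(C)[C@H](O)[C@@H]1C2(OCCO2)CCCC[C@@]1(C)CCO | intermediate
15 | (1S)-1-[(6R,7S)-7-(2-iodoethyl)-7-methyl-1,4-dioxaspiro[4.6]undecan-6-yl]-2-methylpropan-1-ol | CC(C)[C@H](O)[C@@H]1C2(OCCO2)CCCC[C@@]1(C)CCI | intermediate
16 | 1-[(6R,7S)-7-(2-iodoethyl)-7-methyl-1,4-dioxaspiro[4.6]undecan-6-yl]-2-methylpropan-1-one (key-step precursor) | CC(C)C(=O)[C@@H]1C2(OCCO2)CCCC[C@@]1(C)CCI | intermediate
17 | C3 alkylsamarium diiodide derived from 16 (not isolated) | CC(C)C(=O)[C@@H]1C2(OCCO2)CCCC[C@@]1(C)CC[Sm](I)I | intermediate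
18 | trans-fused 6,6-ethylenedioxy-4-isopropyl-1-methylbicyclo[5.3.0]decan-4β-ol (1S,4R,5R; key-step product) | CC(C)[C@]1(O)CC[C@]2(C)CCCCC3(OCCO3)[C@H]21 | intermediate
19 | 4-O-triethylsilyl ether of 18 | CC(C)[C@]1(O[Si](CC)(CC)CC)CC[C@]2(C)CCCCC3(OCCO3)[C@H]21 | intermediate
20 | trans-fused 4-isopropyl-1-methyl-4β-(triethylsilyloxy)bicyclo[5.3.0]decan-6-one | CC(C)[C@]1(O[Si](CC)(CC)CC)CC[C@]2(C)CCCCC(=O)[C@H]21 | intermediate
21 | C6–C7 trimethylsilyl enol ether of 20 (not isolated) | CC(C)[C@]1(O[Si](CC)(CC)CC)CC[C@]2(C)CCCC=C(O[Si](C)(C)C)[C@H]21 | intermediate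
22 | trans-fused 4-isopropyl-1-methyl-4β-(triethylsilyloxy)bicyclo[5.3.0]dec-7-en-6-one | CC(C)[C@]1(O[Si](CC)(CC)CC)CC[C@]2(C)CCC=CC(=O)[C@H]21 | intermediate
23 | 8-methyl C6–C7 trimethylsilyl enol ether (either C8 epimer, not isolated) | CC(C)[C@]1(O[Si](CC)(CC)CC)CC[C@]2(C)CCC(C)C=C(O[Si](C)(C)C)[C@H]21 | intermediate
24 | 4β-(triethylsilyloxy)dauc-7-en-6-one (8-methyl-7-en-6-one) | CC(C)[C@]1(O[Si](CC)(CC)CC)CC[C@]2(C)CCC(C)=CC(=O)[C@H]21 | intermediate
25 | 6-(trimethylsilyloxy)-4β-(triethylsilyloxy)dauca-6,8-diene (not isolated) | CC(C)[C@]1(O[Si](CC)(CC)CC)CC[C@]2(C)CC=C(C)C=C(O[Si](C)(C)C)[C@H]21 | intermediate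
26 | lithium dienolate corresponding to 25 (not isolated) | CC(C)[C@]1(O[Si](CC)(CC)CC)CC[C@]2(C)CC=C(C)C=C(O[Li])[C@H]21 | intermediate
27 | 4β-(triethylsilyloxy)dauc-8-en-6-one | CC(C)[C@]1(O[Si](CC)(CC)CC)CC[C@]2(C)CC=C(C)CC(=O)[C@H]21 | intermediate
28 | 4β-hydroxydauc-8-en-6-one | CC(C)[C@]1(O)CC[C@]2(C)CC=C(C)CC(=O)[C@H]21 | intermediate
29 | dauc-8-ene-4β,6α-diol | CC(C)[C@]1(O)CC[C@]2(C)CC=C(C)C[C@H](O)[C@H]21 | intermediate
30 | 4-[(tert-butyldimethylsilyl)oxy]benzoic acid | CC(C)(C)[Si](C)(C)Oc1ccc(cc1)C(=O)O | starting material
31 | 4β-hydroxydauc-8-en-6α-yl 4-[(tert-butyldimethylsilyl)oxy]benzoate | CC(C)[C@]1(O)CC[C@]2(C)CC=C(C)C[C@H](OC(=O)c3ccc(O[Si](C)(C)C(C)(C)C)cc3)[C@H]21 | intermediate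
32 | 8α,9α-epoxy-4β-hydroxydaucan-6α-yl 4-[(tert-butyldimethylsilyl)oxy]benzoate | CC(C)[C@]1(O)CC[C@]2(C)C[C@@H]3O[C@]3(C)C[C@H](OC(=O)c4ccc(O[Si](C)(C)C(C)(C)C)cc4)[C@H]21 | intermediate
33 | 4β,8β,9α-trihydroxydaucan-6α-yl 4-[(tert-butyldimethylsilyl)oxy]benzoate | CC(C)[C@]1(O)CC[C@]2(C)C[C@H](O)[C@@](C)(O)C[C@H](OC(=O)c3ccc(O[Si](C)(C)C(C)(C)C)cc3)[C@H]21 | intermediate
34 | 4β,8β,9α-trihydroxydaucan-6α-yl 4-hydroxybenzoate (CNP0197754.1) | CC(C)[C@]1(O)CC[C@]2(C)C[C@H](O)[C@@](C)(O)C[C@H](OC(=O)c3ccc(O)cc3)[C@H]21 | target

**Step count and risks**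

Total step count: 21. Longest linear sequence: 21 steps (from cycloheptane-1,3-dione **1** to **34**; the aryl acid **30** is purchased).

Steps most likely to fail:

Step 10 (key step). The alkylsamarium may be protonated, for instance by the α-hydrogen at C5, or the iodide may simply be reduced before addition to the hindered isopropyl ketone; chelate control at C4 may also be incomplete. The fallback sets out from **16** and replaces the single-electron Barbier by a polar anionic cyclisation. Iodine–lithium exchange with t-BuLi (2.2 equiv, pentane/Et2O, −78 °C) is faster than carbonyl addition to the hindered ketone and gives the primary alkyllithium F1, which adds to the C4 ketone on warming. The dioxolane again forces the isopropyl group to the C5–H side. The fallback returns to the route at **18**.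

Step 7. The tethered B–H may fail to reach the hindered C5=C4 bond, or a second borane may add intermolecularly from the open face, which would erode the facial control at C5. The fallback sets out from **12** and uses a silicon tether that can only react intramolecularly. Hydrosilylation of the vinyl group with Ph2SiH2 and RhCl(PPh3)3 gives the primary diphenylsilane F2. Intramolecular hydrosilylation at high dilution with Pt2[(CH2=CHSiMe2)2O]3 closes the 1,1-diphenylsilacyclohexane F3, with silicon on C4 and hydrogen on C5 from the face of the tether. Tamao–Fleming oxidation under basic conditions (t-BuOOH, KH, Bu4NF, DMF) then returns to the route at **14**.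

Step 15. Enolisation may run toward the C8 methyl group or toward C5 instead of C9, giving the exocyclic alkene or β-elimination of the silyloxy group; the β,γ-enone may also reconjugate on work-up. The fallback sets out from **24** and moves the double bond under acid instead of through an enolate. Ketalisation with ethylene glycol and PPTS in benzene with water removal should shift the alkene out of conjugation, as in the ketalisation of steroidal 4-en-3-ones, to give the 8,9-unsaturated dioxolane F4. Brief hydrolysis with aqueous oxalic acid on silica gel then returns to the route at **27**.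

**Further compounds**

F1 | step 10 | primary alkyllithium from iodine–lithium exchange of 16 | CC(C)C(=O)[C@@H]1C2(OCCO2)CCCC[C@@]1(C)CC[Li]
F2 | step 7 | (6Z,7S)-7-[2-(diphenylsilyl)ethyl]-7-methyl-6-(2-methylpropylidene)-1,4-dioxaspiro[4.6]undecane | CC(C)/C=C1\C2(OCCO2)CCCC[C@@]1(C)CC[SiH](c3ccccc3)c4ccccc4
F3 | step 7 | 1,1-diphenylsilacyclohexane with silicon bridging C3 and C4, trans-fused to the dioxaspiro ring | CC(C)[C@@H]1[Si](c3ccccc3)(c4ccccc4)CC[C@]2(C)CCCCC5(OCCO5)[C@@H]12
F4 | step 15 | 6,6-ethylenedioxy-4β-(triethylsilyloxy)dauc-8-ene | CC(C)[C@]1(O[Si](CC)(CC)CC)CC[C@]2(C)CC=C(C)CC3(OCCO3)[C@H]21
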